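The easy step comes first: solid X goes into solution as D, E takes D away, and L lies beyond this pair.

    D + E → G + Z (k1 = 0.00406 L mol⁻¹ s⁻¹, Ea1 = 85.0 kJ mol⁻¹)
    G ⇌ L (K2 = 1.94, k2 = 0.00421 s⁻¹, Ea2 = 110 kJ mol⁻¹, ΔH2 = −39.0 kJ mol⁻¹)
    G ⇌ Q (K3 = 3.2, k3 = 6.86 × 10⁻⁴ s⁻¹, Ea3 = 98.0 kJ mol⁻¹, ΔH3 = −4.00 kJ mol⁻¹)
    J ⇌ L, rate k4*(cs4 - [L]) while solid is left; crystals form when [L] > cs4 (cs4 = 9.4 mM, k4 = 0.0511 s⁻¹)
    X ⇌ D, rate k5*(cs5 - [D]) while solid is left; crystals form when [D] > cs5 (cs5 = 0.12 M, k5 = 0.00169 s⁻¹)
    (constants at 90 °C)

common to all: X 0.30 M; E 1.80 equiv; time 10 min

| charge | temperature |
|---|---|
| north-east | 90 °C |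
| south-west | 140 °C |
| north-west | 115 °C |

- L is meant together with its J
- solid, in amounts per volume of the solution: J, X
- all constants are for 90 °C and move with temperature by the activation energies and enthalpies
- at the start none of X is in solution
- what has only dissolved of X counts as not reacted

- the best flask by amount of L, in percent of the X charged; "all alike" if 1.5 percentage points covers them all (north-east / south-west / north-west / all alike)
- amount of L at the end, in percent of the X charged, north-east
- amount of L at the end, in percent of the X charged, south-west
- amount of L at the end, in percent of the X charged, north-west

As paces at the charged amounts, dissolving runs at 0.1 min⁻¹, and the first step, pseudo-first-order in D with E at 0.540 M, runs at 0.132 min⁻¹ in north-east. Where arrival of D equals its removal, D stands at the solubility times the dissolving pace over the sum of the two paces: this held level of D comes to 17.4 % of the X charged in north-east. In north-east D closes on it with a time of 4.29 min, shorter than the 10 min allowed, so D should stand close to the level by the end. In south-west the first step runs 30 times faster, while the dissolving constant carries no activation energy, so the held level falls to 0.996 % and more of the dissolving X gets through. The equilibrium between G and dissolved L moves the other way, its constant falling from 1.94 in north-east to 0.406 in south-west. This reckoning goes no further than a direction: with the two trends opposed, it favours the middle flask, north-west, and puts no number on L.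

The forecast gives 5.5 % for north-east, 5.6 % for south-west and 14.8 % for north-west, the best being north-west, on the ground that in the middle flask “early crystallisation of J keeps drawing G toward L before Q catches up”.

The simulation gives 5.77 % in north-east, 6.09 % in south-west and 16.5 % in north-west, so north-west leads. Conversion of X at the end is highest in south-west, at 38.2 % against 13.6 % in north-east and 31.1 % in north-west. D reads 16.0 % in north-east at 10.0 min against the held level of 17.4 %, reckoned with E as charged, and 1.25 % in south-west against 0.996 %, reckoned the same way, while E there reads 78.8 % of its charge.

A further flask, like north-east but with 7.20 equiv of E, has a held level of 6.46 %. Its run reads D at 6.63 % and L at 13.9 % at 10.0 min.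

The constants used here come from no measurement; what happens was integrated by code.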